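Follow the left-handed product: it forms at a rate proportional to reagent, free catalyst and left-handed substrate, so ask how these three shift with the catalyst charge.

left-handed substrate 0.41 M; reagent 0.492 M; free catalyst 9.4 mM; impurity 8.8 mM; right-handed substrate 0.41 M

    reagent + free catalyst + left-handed substrate → free catalyst + left-handed product (k1 = 60 M⁻² s⁻¹)
    reagent + free catalyst + right-handed substrate → free catalyst + right-handed product (k2 = 26 M⁻² s⁻¹)
    reagent ⇌ dormant form (K3 = 0.45, k3 = 0.22 s⁻¹)
    free catalyst + impurity → spent catalyst (k4 = 25 M⁻¹ s⁻¹)

- apparent order in free catalyst when 20 % of the left-handed substrate and right-handed substrate together are converted (percent change of the rate of making left-handed product for one percent more free catalyst charged)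

- free catalyst is single-handed; left-handed substrate and right-handed substrate are mirror images of each other, charged as a racemate, each of them at the stated concentration
- charge of left-handed substrate (flask): 0.41 M

Compare flasks at equal conversion, not at equal time. Both substrates are consumed along the same integral of reagent times free catalyst, so equal conversion means equal left-handed substrate and an equal sum of reagent and dormant form. What can still move is free catalyst and the split of that sum.

Impurity takes free catalyst one for one. In this flask 0.600 mM of free catalyst stands over the impurity; call this the catalyst margin, free catalyst charged minus impurity charged. Free catalyst is then impurity left plus margin. Impurity left depends on the time integral of free catalyst, so if that integral stays equal, each extra millimole per litre charged stands as extra free catalyst. The order is then the charge over the free catalyst at the mark.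

Reckon that free catalyst in two ways. By the clock, with the mark at 0.0332 min:

free catalyst = margin ÷ (1 − (impurity charged ÷ catalyst charged) × exp(−25 M⁻¹ s⁻¹ × margin × time)) = 6.57 mM

By conversion, without the clock, take the mean constant and a logarithmic mean of reagent, from its charge down to its balanced value 0.226 M:

integral of reagent times catalyst = 0.00519 M^2 s

mean reagent = 0.342 M

free catalyst = 6.62 mM

The orders are 1.43 and 1.42, from different inputs, so trust the lower end at about that value.

Reagent adds to it. The relaxation half-life is 0.978 s, and the mark comes at about twice that. Reckoned against the balance of the full reagent charge, with consumption left out, the gap of dormant form has decayed to 0.0372 M at the mark; consumed reagent lowers the balance and narrows the gap in the flask. Carrying that decayed gap through a shorter run adds about 0.332, which I take as a high figure, since consumption is left out of it. Take 1.76 as the upper end and commit to the middle, 1.60.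

The forecast gives 1.68, holding that “extra catalyst survives disproportionately”.

The simulation gives 1.7, higher than my middle and inside the range. In this flask, per free catalyst at the charged amounts, the two product steps together run at 1040 min⁻¹ against 13 min⁻¹ for the loss to impurity, 78.9 times faster. Even so, the impurity step has 97 % of its turnover behind it after 1.20 min, and at 6.00 min free catalyst stands at 6.41 % of the catalyst charged, the margin's share being 6.38 %, with impurity at 0.0290 % of its charge.

(The numbers were set for the occasion.)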